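**Plan**

1. Retrosynthesis: the central C–C single bond of the diene is cut first (Suzuki–Miyaura), giving an oxolane alkenylboronate and a 3-(2-iodoethenyl)isocoumarin. The isocoumarin is then cut at C3–C4 and O2–C1 back to a chlorinated orsellinate, and the oxolane is cut at C3–C4.
2. Enabling feature: in the oxolane (O1, C2 dienyl, C3 OH, C4 H2, C5 CH3) the unit CH3–C5–C4 is an acetone residue bound through O1 to C2 and aldol-linked to the carbinol C3. O1, C2, C3, C4, C5 and the methyl group are therefore all present in the isopropylidene ketal of the C2/C3 diol, of which the oxolane is an isomer.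
3. Forward, oxolane half: (R)-glyceraldehyde acetonide → E-alkenylboronate → ketal opened to a secondary 2-propenyl ether and primary alcohol → aldehyde → the oxolane ring closes in step 4 by C4 attacking C3, with silane reduction at C5 in the same flask.
4. Forward, isocoumarin half: methyl orsellinate → chlorination → MOM ethers → acetylation of the toluate anion and enol lactonisation (pyranone ring, step 7) → Riley oxidation → Takai iodo-olefination → phenols freed. The chain is joined last (step 11) with no protecting group left.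
5. Stereochemistry: C2 from the chiral pool; C3 (trans to C2) in the ring-closing C–C bond formation under control of C2; C5 (methyl cis to the C2 substituent) by hydride attack cis to O-3 on the oxolanylium ion; both alkenes E from chromium-mediated olefinations, retained in the coupling.

Key step: step 4

Remark: oxolane numbering is O1, C2 (dienyl), C3 (OH), C4 (CH2), C5 (CH3); the SMILES corresponds to (2S,3R,5R), i.e. 2,3-trans and 2,5-cis, with an (E,E)-diene. B(pin) stands for 4,4,5,5-tetramethyl-1,3,2-dioxaborolan-2-yl.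

**Route**

Step 1
Reactants: 1 (4R)-2,2-dimethyl-1,3-dioxolane-4-carbaldehyde
Product: 2 2-[(E)-2-[(4S)-2,2-dimethyl-1,3-dioxolan-4-yl]ethenyl]-4,4,5,5-tetramethyl-1,3,2-dioxaborolane
Conditions: Cl2CHB(pin), CrCl2, LiI, THF, 23 °C
Reagents that add atoms: 2-(dichloromethyl)-4,4,5,5-tetramethyl-1,3,2-dioxaborolane, CC1(C)OB(C(Cl)Cl)OC1(C)C
Why: Takai–Utimoto boryl olefination, in which the geminal dichromium species adds to the aldehyde and eliminates to the E-alkenylboronate under non-basic conditions that should leave the α-stereocentre untouched (its descriptor changes from R to S only because the ligand ranks change).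

Step 2
Reactants: 2 2-[(E)-2-[(4S)-2,2-dimethyl-1,3-dioxolan-4-yl]ethenyl]-4,4,5,5-tetramethyl-1,3,2-dioxaborolane
Product: 4 (2S,3E)-2-(prop-1-en-2-yloxy)-4-(4,4,5,5-tetramethyl-1,3,2-dioxaborolan-2-yl)but-3-en-1-ol, via trimethylsilyl ether 3 (not isolated)
Conditions: TMSOTf, iPr2NEt, CH2Cl2, 0 °C; then K2CO3 (cat.), MeOH, 0 °C; Et3N-washed silica
Reagents that add atoms: none
Why: silyl triflate/amine fragmentation of a ketal to an enol ether, in which the silyl group should go to the less hindered primary oxygen, the tertiary oxocarbenium ion left on the secondary oxygen loses a methyl proton to give the 2-propenyl ether, and methanolysis removes the primary silyl group without touching the stereocentre.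

Step 3
Reactants: 4 (2S,3E)-2-(prop-1-en-2-yloxy)-4-(4,4,5,5-tetramethyl-1,3,2-dioxaborolan-2-yl)but-3-en-1-ol
Product: 5 (2S,3E)-2-(prop-1-en-2-yloxy)-4-(4,4,5,5-tetramethyl-1,3,2-dioxaborolan-2-yl)but-3-enal
Conditions: Dess–Martin periodinane, pyridine, CH2Cl2, 0 °C; cold filtration, used at once
Reagents that add atoms: none
Why: Dess–Martin oxidation of the primary alcohol under pyridine buffering, chosen because it should neither hydrolyse the enol ether nor epimerise the doubly activated C2–H.

Step 4
Reactants: 5 (2S,3E)-2-(prop-1-en-2-yloxy)-4-(4,4,5,5-tetramethyl-1,3,2-dioxaborolan-2-yl)but-3-enal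
Product: 7 (2S,3R,5R)-5-methyl-2-[(E)-2-(4,4,5,5-tetramethyl-1,3,2-dioxaborolan-2-yl)ethenyl]oxolan-3-ol, via oxolanylium aldolate 6 (not isolated)
Conditions: BF3·OEt2 (1.5 equiv), Et3SiH (10 equiv), CH2Cl2 (0.01 M, slow addition of 5), −78 → −40 °C; aq. NaHCO3
Reagents that add atoms: none
Why: Proposed new method: BF3 activates the aldehyde C3=O of 5 and the terminal carbon (C4) of the tethered 2-alkoxypropene adds to it in a Mukaiyama-aldol/Prins-type step to give the 2-methyloxolan-2-ylium aldolate 6, which Et3SiH reduces at C5 before it can revert or lose a proton. The closest known reaction types are the Lewis-acid addition of 2-alkoxypropenes to aldehydes (acetone-aldol surrogates), Prins cyclisations in which an alkene closes an oxolane by 5-endo attack on an oxygen-stabilised cation, and the silane reduction of furanosyl hemiketals through the same kind of oxolanylium ion. The oxolane (O1, C2, C3, C4, C5) closes 5-endo-trig with respect to the enol ether C4=C5 and exo with respect to the carbonyl group, a mode that is strained for enolates but open to this late, cation-like transition state in which the C5–O1 bond can twist out of the enol ether plane. C3 is set in the C–C bond formation by the C2 stereocentre: the BF3-bound carbonyl oxygen should eclipse C2–H and not the alkenyl group, so that O-3 ends up trans to the C2 substituent, and the trans aldolate is also the more stable one should the addition be reversible. C5 is set by the C3 oxygen: hydride should enter the envelope of 6 from the inside, on the face of the pseudoaxial C3–O–BF3 group, which places H-5 cis to O-3 and the methyl group trans to the hydroxyl and cis to the C2 substituent, as in the reduction of 2-deoxyribofuranose-derived hemiketals. The step needs carbonyl activation to win over Claisen rearrangement of the allyl vinyl ether, ionisation of the allylic C2–O1 bond and protonation of the enol ether; monodentate BF3 at −78 °C, slow addition at high dilution and a large excess of silane are chosen for this, and the alkenylboronate is too electron-poor to compete as a π-nucleophile.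

Step 5
Reactants: 8 methyl 2,4-dihydroxy-6-methylbenzoate (methyl orsellinate)
Product: 9 methyl 3-chloro-4,6-dihydroxy-2-methylbenzoate
Conditions: SO2Cl2 (1.05 equiv), Et2O, 0 → 23 °C
Reagents that add atoms: sulfuryl chloride, ClS(Cl)(=O)=O
Why: electrophilic aromatic chlorination, expected at the ring carbon next to the methyl group because it is para to the ester-chelated hydroxyl and ortho to the free hydroxyl, in preference to the carbon flanked by both hydroxyls.

Step 6
Reactants: 9 methyl 3-chloro-4,6-dihydroxy-2-methylbenzoate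
Product: 10 methyl 3-chloro-4,6-bis(methoxymethoxy)-2-methylbenzoate
Conditions: NaH, MOMCl, DMF, 0 → 23 °C
Reagents that add atoms: chloromethyl methyl ether, COCCl
Why: Williamson-type O-alkylation of both phenoxides (NaH is needed for the hydrogen-bonded ortho hydroxyl), giving acetal ethers that tolerate the amide base of step 7 and are removed by mild acid in step 10.

Step 7
Reactants: 10 methyl 3-chloro-4,6-bis(methoxymethoxy)-2-methylbenzoate
Product: 12 5-chloro-6,8-bis(methoxymethoxy)-3-methyl-1H-isochromen-1-one, via keto ester 11 (not isolated)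
Conditions: LiN(iPr)2 (2.2 equiv), THF, −78 °C; MeC(O)N(OMe)Me, −78 → 0 °C; AcOH; solvent exchange to toluene, DBU (0.3 equiv), 80 °C
Reagents that add atoms: N-methoxy-N-methylacetamide, CON(C)C(C)=O
Why: lateral (benzylic) lithiation ortho to the ester and acylation by the N-methoxy-N-methylamide should give keto ester 11, whose enol oxygen then attacks the neighbouring ester (6-exo-trig enol lactonisation with loss of methanol) to close the isocoumarin ring.

Step 8
Reactants: 12 5-chloro-6,8-bis(methoxymethoxy)-3-methyl-1H-isochromen-1-one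
Product: 13 5-chloro-6,8-bis(methoxymethoxy)-1-oxo-1H-isochromene-3-carbaldehyde
Conditions: SeO2, 1,4-dioxane, 100 °C
Reagents that add atoms: selenium dioxide, O=[Se]=O
Why: Riley oxidation of the C3 methyl group, which is allylic to the C3=C4 enol-lactone double bond (as in 2-methylchromones) and carries the only allylic C–H bonds in the molecule.

Step 9
Reactants: 13 5-chloro-6,8-bis(methoxymethoxy)-1-oxo-1H-isochromene-3-carbaldehyde
Product: 14 5-chloro-3-[(E)-2-iodoethenyl]-6,8-bis(methoxymethoxy)-1H-isochromen-1-one
Conditions: CHI3, CrCl2, THF–1,4-dioxane, 0 → 23 °C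
Reagents that add atoms: iodoform, IC(I)I
Why: Takai olefination, which should convert the conjugated aldehyde into the E-alkenyl iodide and leave the lactone, the aryl chloride and the acetal ethers alone.

Step 10
Reactants: 14 5-chloro-3-[(E)-2-iodoethenyl]-6,8-bis(methoxymethoxy)-1H-isochromen-1-one
Product: 15 5-chloro-6,8-dihydroxy-3-[(E)-2-iodoethenyl]-1H-isochromen-1-one
Conditions: TFA–CH2Cl2 (1:4), 0 → 23 °C; aqueous work-up
Reagents that add atoms: none
Why: acid cleavage of both methoxymethyl acetals at a stage where only acid-stable groups (alkenyl iodide, isocoumarin) are present, so that no acid is needed once the dienyl oxolane exists.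

Step 11
Reactants: 7 (2S,3R,5R)-5-methyl-2-[(E)-2-(4,4,5,5-tetramethyl-1,3,2-dioxaborolan-2-yl)ethenyl]oxolan-3-ol; 15 5-chloro-6,8-dihydroxy-3-[(E)-2-iodoethenyl]-1H-isochromen-1-one
Product: 16 5-chloro-6,8-dihydroxy-3-[(1E,3E)-4-[(2S,3R,5R)-3-hydroxy-5-methyloxolan-2-yl]buta-1,3-dien-1-yl]-1H-isochromen-1-one
Conditions: PdCl2(dppf) (5 mol %), K3PO4 (5 equiv), degassed THF–H2O (4:1), 40 °C; then NaH2PO4 buffer (pH 4)
Reagents that add atoms: none
Why: Suzuki–Miyaura coupling of an alkenylboronate with an alkenyl iodide, which should proceed with retention of both alkene geometries and tolerate the free alcohol and phenols (as phenoxides under excess base, reprotonated at pH 4).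

**Compound list**

1 | (4R)-2,2-dimethyl-1,3-dioxolane-4-carbaldehyde | O=C[C@H]1COC(C)(C)O1 | starting material
2 | 2-[(E)-2-[(4S)-2,2-dimethyl-1,3-dioxolan-4-yl]ethenyl]-4,4,5,5-tetramethyl-1,3,2-dioxaborolane | CC1(C)OB(/C=C/[C@H]2COC(C)(C)O2)OC1(C)C | intermediate
3 | trimethyl{[(2S,3E)-2-(prop-1-en-2-yloxy)-4-(4,4,5,5-tetramethyl-1,3,2-dioxaborolan-2-yl)but-3-en-1-yl]oxy}silane | CC1(C)OB(/C=C/[C@H](OC(C)=C)CO[Si](C)(C)C)OC1(C)C | intermediate
4 | (2S,3E)-2-(prop-1-en-2-yloxy)-4-(4,4,5,5-tetramethyl-1,3,2-dioxaborolan-2-yl)but-3-en-1-ol | CC1(C)OB(/C=C/[C@H](OC(C)=C)CO)OC1(C)C | intermediate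
5 | (2S,3E)-2-(prop-1-en-2-yloxy)-4-(4,4,5,5-tetramethyl-1,3,2-dioxaborolan-2-yl)but-3-enal | CC1(C)OB(/C=C/[C@H](OC(C)=C)C=O)OC1(C)C | intermediate
6 | (2S,3R)-5-methyl-2-[(E)-2-(4,4,5,5-tetramethyl-1,3,2-dioxaborolan-2-yl)ethenyl]-3-(trifluoroboranuidyloxy)-3,4-dihydro-2H-furan-1-ium (zwitterion) | CC1=[O+][C@@H](/C=C/B2OC(C)(C)C(C)(C)O2)[C@H](O[B-](F)(F)F)C1 | intermediate
7 | (2S,3R,5R)-5-methyl-2-[(E)-2-(4,4,5,5-tetramethyl-1,3,2-dioxaborolan-2-yl)ethenyl]oxolan-3-ol | C[C@@H]1C[C@@H](O)[C@H](/C=C/B2OC(C)(C)C(C)(C)O2)O1 | intermediate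
8 | methyl 2,4-dihydroxy-6-methylbenzoate | COC(=O)c1c(C)cc(O)cc1O | starting material
9 | methyl 3-chloro-4,6-dihydroxy-2-methylbenzoate | COC(=O)c1c(C)c(Cl)c(O)cc1O | intermediate
10 | methyl 3-chloro-4,6-bis(methoxymethoxy)-2-methylbenzoate | COCOc1cc(OCOC)c(C(=O)OC)c(C)c1Cl | intermediate
11 | methyl 3-chloro-4,6-bis(methoxymethoxy)-2-(2-oxopropyl)benzoate | COCOc1cc(OCOC)c(C(=O)OC)c(CC(C)=O)c1Cl | intermediate
12 | 5-chloro-6,8-bis(methoxymethoxy)-3-methyl-1H-isochromen-1-one | Cc1cc2c(Cl)c(OCOC)cc(OCOC)c2c(=O)o1 | intermediate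
13 | 5-chloro-6,8-bis(methoxymethoxy)-1-oxo-1H-isochromene-3-carbaldehyde | O=Cc1cc2c(Cl)c(OCOC)cc(OCOC)c2c(=O)o1 | intermediate
14 | 5-chloro-3-[(E)-2-iodoethenyl]-6,8-bis(methoxymethoxy)-1H-isochromen-1-one | I/C=C/c1cc2c(Cl)c(OCOC)cc(OCOC)c2c(=O)o1 | intermediate
15 | 5-chloro-6,8-dihydroxy-3-[(E)-2-iodoethenyl]-1H-isochromen-1-one | I/C=C/c1cc2c(Cl)c(O)cc(O)c2c(=O)o1 | intermediate
16 | 5-chloro-6,8-dihydroxy-3-[(1E,3E)-4-[(2S,3R,5R)-3-hydroxy-5-methyloxolan-2-yl]buta-1,3-dien-1-yl]-1H-isochromen-1-one | C[C@@H]1C[C@@H](O)[C@H](/C=C/C=C/c2cc3c(Cl)c(O)cc(O)c3c(=O)o2)O1 | target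

**Step count**

Total: 11 steps. Longest linear sequence: 7 steps (steps 5 to 11); the oxolane half takes steps 1 to 4 and joins in step 11.

**Steps most likely to fail**

1. Step 4. The intramolecular C–C bond formation may lose to [3,3]-sigmatropic rearrangement of the allyl vinyl ether, to protonation or direct reduction of the enol ether, or it may proceed with poor facial selectivity at C3. The fallback uses known chemistry and closes the ring at O1–C5 after an intermolecular acetone aldol; it sets out from 2 and comes back at 7. Hydrolysis of the acetonide (aq. AcOH) should give (2S,3E)-4-(4,4,5,5-tetramethyl-1,3,2-dioxaborolan-2-yl)but-3-ene-1,2-diol F1. TESCl and imidazole should give the bis(triethylsilyl) ether F2. Swern oxidation, which converts a primary triethylsilyl ether directly into the aldehyde, should give the α-silyloxy aldehyde F3. A BF3·OEt2-mediated Mukaiyama aldol addition of 2-(trimethylsilyloxy)propene under non-chelation control should give the 1,2-anti aldol (4R,5S,6E)-4-hydroxy-7-B(pin)-5-(triethylsilyloxy)hept-6-en-2-one F4. Reductive etherification of this silyloxy ketone (Et3SiH, BiBr3 cat., MeCN) should close the oxolane and set C5 by the same hydride delivery cis to O-3, giving 7.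

2. Step 2. The ketal may open with the wrong regiochemistry (silyl group on the secondary oxygen), or the allylic C–O bond may ionise. The fallback builds the 2-propenyl ether by carbonyl methylenation of an acetate; it sets out from 2 and comes back at 4. Hydrolysis (aq. AcOH) should give the diol F5 (same constitution as F1). TBSCl and imidazole should silylate the primary hydroxyl to give (2S,3E)-1-(tert-butyldimethylsilyloxy)-4-B(pin)-but-3-en-2-ol F6. Ac2O, pyridine and DMAP should give the secondary acetate F7. Cp2TiMe2 in toluene at 65 °C should methylenate the ester carbonyl to the 2-propenyl ether F8, and TBAF in THF should then free the primary alcohol 4.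

3. Step 7. The base-mediated enol lactonisation may stall at the keto ester, or the methoxide set free may reopen the lactone. The fallback closes the ring under acid at the cost of the protecting groups; it sets out from keto ester 11, isolated after the AcOH quench, and comes back at 12. TFA in CH2Cl2 should bring about cyclodehydration together with loss of both methoxymethyl groups to give 5-chloro-6,8-dihydroxy-3-methyl-1H-isochromen-1-one F9. NaH and MOMCl in DMF should then restore the two acetal ethers and give 12.

**Further compounds**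

F1 | step 4 | (2S,3E)-4-(4,4,5,5-tetramethyl-1,3,2-dioxaborolan-2-yl)but-3-ene-1,2-diol | CC1(C)OB(/C=C/[C@H](O)CO)OC1(C)C
F2 | step 4 | 2-[(1E,3S)-3,4-bis(triethylsilyloxy)but-1-en-1-yl]-4,4,5,5-tetramethyl-1,3,2-dioxaborolane | CC1(C)OB(/C=C/[C@H](O[Si](CC)(CC)CC)CO[Si](CC)(CC)CC)OC1(C)C
F3 | step 4 | (2S,3E)-4-(4,4,5,5-tetramethyl-1,3,2-dioxaborolan-2-yl)-2-(triethylsilyloxy)but-3-enal | CC1(C)OB(/C=C/[C@H](O[Si](CC)(CC)CC)C=O)OC1(C)C
F4 | step 4 | (4R,5S,6E)-4-hydroxy-7-(4,4,5,5-tetramethyl-1,3,2-dioxaborolan-2-yl)-5-(triethylsilyloxy)hept-6-en-2-one | CC(=O)C[C@@H](O)[C@@H](O[Si](CC)(CC)CC)/C=C/B1OC(C)(C)C(C)(C)O1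
F5 | step 2 | (2S,3E)-4-(4,4,5,5-tetramethyl-1,3,2-dioxaborolan-2-yl)but-3-ene-1,2-diol | CC1(C)OB(/C=C/[C@H](O)CO)OC1(C)C
F6 | step 2 | (2S,3E)-1-(tert-butyldimethylsilyloxy)-4-(4,4,5,5-tetramethyl-1,3,2-dioxaborolan-2-yl)but-3-en-2-ol | CC1(C)OB(/C=C/[C@H](O)CO[Si](C)(C)C(C)(C)C)OC1(C)C
F7 | step 2 | (2S,3E)-1-(tert-butyldimethylsilyloxy)-4-(4,4,5,5-tetramethyl-1,3,2-dioxaborolan-2-yl)but-3-en-2-yl acetate | CC1(C)OB(/C=C/[C@H](OC(C)=O)CO[Si](C)(C)C(C)(C)C)OC1(C)C
F8 | step 2 | tert-butyldimethyl{[(2S,3E)-2-(prop-1-en-2-yloxy)-4-(4,4,5,5-tetramethyl-1,3,2-dioxaborolan-2-yl)but-3-en-1-yl]oxy}silane | CC1(C)OB(/C=C/[C@H](OC(C)=C)CO[Si](C)(C)C(C)(C)C)OC1(C)C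
F9 | step 7 | 5-chloro-6,8-dihydroxy-3-methyl-1H-isochromen-1-one | Cc1cc2c(Cl)c(O)cc(O)c2c(=O)o1
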